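## Structural features

Betaethrin H (19) is an achiral diaryl ether. Ring A is a 1,2,3,5-tetrasubstituted benzene with a palmitoyloxymethyl group at C1, the ether oxygen at C2, a free hydroxyl at C3 and a methoxy group at C5 (hydrogens at C4 and C6); ring B is a 3-hydroxy-5-methylphenyl group bound through the C2 oxygen. There is no stereocentre and no stereogenic double bond, so no stereocentres stand next to each other and all stereochemistry that appears on the way is transient. The fragile parts are the benzylic ester (cleaved by hydrogenolysis, alkoxide and strong acid) and the two free phenols on electron-rich rings (sensitive to oxidants), so all three are formed or unveiled at the very end. The real difficulty is threefold. The ether oxygen at C2 lies between substituents at C1 and C3 on an electron-rich ring, a poor setting for nucleophilic aromatic substitution or copper-mediated coupling. The oxygens at C3 and C5 must end as hydroxyl and methyl ether and not the reverse. The last acylation must pick the primary alcohol in the presence of two phenols.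

The key step exploits the 1,3-relationship of the C3 and C5 oxygens across unsubstituted C4. Ring A is a cyclohexane-1,3-dione at a lower oxidation level, and C2 is then the alpha-carbon of the C3 carbonyl, so it can receive the aryloxy group while still part of an unhindered open chain. In that dione the C3 carbonyl lies next to the aryloxy-bearing C2 and the C5 carbonyl next to the C6 methylene, and this difference places the methyl group on the C5 oxygen before aromatisation. The C1 hydroxymethyl group travels as a tert-butyldiphenylsilyl ether, because a tert-butyldimethylsilyl ether would not survive the acidic methanol of step 6. The ring B phenol travels as a benzyl ether that is removed before the benzylic ester exists.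

## Logic of the disconnections

19 is cut at the benzylic CH2–O bond of the ester into 17 and 18. The ester is the most fragile function and is therefore made last. The cut removes the C16 chain and leaves a small triol. The forward step must esterify only the primary alcohol in the presence of two phenols, which calls for activation of the alcohol and not of the acid.

17 is traced to 15 (through 16) by restoring the benzyl group on the ring B oxygen and the silyl group on the benzylic oxygen. Both masks are needed through the basic and oxidative steps. In 15 only the C3 hydroxyl is free. The forward hydrogenolysis must cleave the aryl benzyl ether without touching the benzylic C–O bond of ring A, which is why the silyl group is still in place at that moment and why the ester is not yet present.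

15 is taken back to 12 (through 13 and 14) by giving up aromaticity, adding back the hydrogens at C1 and C2 so that C3 becomes a ketone and C5 a methyl enol ether. At this level the two oxygens are chemically different and the aryloxy carbon is sp3. The demand is a dehydrogenation mild enough for the benzyl ether and ring B, and one that does not expose the new phenol to the oxidant.

12 is cut at the C5–OMe bond to 11. This exposes the plain dione. The forward etherification must choose the C5 carbonyl over C3 and must spare the silyl ether, which fixes the choice of silyl group.

11 is traced to 9 (through 10) by adding a methoxycarbonyl group at C6. The ester is the activating group that makes C6 a soft carbanion in the ring-forming step and leaves no trace. Its removal must be close to neutral.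

9 is cut at C1–C6 and C4–C5 into 6 and 7 (through 8). This is the ring-forming step. It reduces ring A to an open-chain enone that already carries the aryloxy group and to a bulk diester. The forward step needs conjugate addition at the beta-carbon of 6 and ring closure through the methyl group.

6 is cut at its C=C bond (C1=C2 of ring A) into 4 and 5. An olefination fixes C2 as the reacting carbon, which a condensation of an unsymmetrical ketone could not guarantee. 5 is bought. The demand is an olefination of a fully substituted phosphonate carbanion with an enolisable aldehyde; the geometry is irrelevant.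

4 is cut at the C2–O bond into 2 and 3. The ring B oxygen is joined to an electrophilic carbenoid carbon and not to a hindered arene. 3 is bought. The insertion into the O–H bond must outrun attack on the electron-rich ring of 2.

2 is cut at the O–benzyl bond to 1. The step desymmetrises a cheap diol with a group that lasts to step 8. The mono-alkylation is statistical and needs an excess of 1.

## Other disconnections considered

Alternative 1: The cut runs through ring B. The ether-bearing carbon and one neighbouring CH are taken out as an alkyne, the other four carbons as a diene. In the forward sense the aryl ethynyl ether A2 (tert-butyl{[2-(ethynyloxy)-5-methoxy-3-(methoxymethoxy)phenyl]methoxy}dimethylsilane) would add across C3 and C6 of the protected pyrone A3 (4-(methoxymethoxy)-6-methyl-2H-pyran-2-one). Decarboxylative cycloreversion of the bridged adduct would then close ring B and give the fully protected diaryl ether A1.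
- In its favour: the ether oxygen is never joined to a hindered arene by coupling. The polarity of the partners (nucleophilic terminal alkyne carbon, electrophilic pyrone C6) should fix the orientation. The ring is formed aromatic, and A3 is one step from a bulk chemical.
- Against it here: the ring that is built is the easy one, which is available intact in 1. The demanding ring A, with three differentiated oxygens and the hydroxymethyl group, must still be made by a separate sequence before A2 exists. A 2,6-disubstituted aryl ynol ether is hard to make and prone to hydration and polymerisation. A 4-alkoxypyrone is an electron-rich diene, poorly matched with an electron-rich alkyne, so the cycloaddition would need temperatures that threaten the acetal and silyl groups.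
- Comparison: on structure the two plans are equal in avoiding an aryl–oxygen coupling at congested C2, but the chosen plan spends its key step on ring A, where the complexity lies. On mechanism the alternative is the better in delivering an arene at the right oxidation level in one operation, where the chosen plan needs steps 5 to 7; against that, it relies on a thermally forced, electronically mismatched cycloaddition in place of a polarity-matched ionic annulation. On step economy its convergence is an advantage, yet the separate construction of ring A and three deprotections should make it longer than the nine steps planned here.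

Alternative 2: Ring A is cut at C3–C4, C5–C6 and C2–C3 into a four-carbon cyclobutenone and a two-carbon alkyne. Heating the cyclobutenone A5 (4-[3-(tert-butyldimethylsilyloxy)-5-methylphenoxy]-3-[(tert-butyldimethylsilyloxy)methyl]cyclobut-2-en-1-one) with methoxyacetylene A6 would open the four-membered ring to a vinylketene, which adds the alkyne in a [2+2] sense (C3–C4 and C5–C6 bonds). A second four-electron ring opening, a six-electron electrocyclisation (C2–C3 bond) and tautomerisation would give phenol A4 (Danheiser benzannulation).
- In its favour: one step lays down the whole substitution pattern of ring A. The C3 hydroxyl comes from the ketene carbonyl and the C5 methoxy group from the alkyne, so the two oxygens differ by origin and not by a selective reaction. No dehydrogenation is needed, and both silyl groups of A4 would fall in one fluoride step.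
- Against it here: A5 is itself a demanding target, a strained enone with an aryloxy group on its sp3 carbon and a silyloxymethyl group on the alkene, for which no short and regiochemically safe preparation is evident. A donor on the sp3 carbon alters the ease and sense of the ring opening. A6 is a volatile, unstable alkyne that must be freshly made and used in excess. The phenolic silyl ether of ring B must survive prolonged heating.
- Comparison: on structure the alternative is the better in how it differentiates the C3 and C5 oxygens (step 6 of the chosen plan depends on a regioselective etherification), and equal in placing the aryloxy group on an sp3 carbon before ring A exists. On mechanism it is a pericyclic cascade with well-defined regiochemistry but high thermal demand, against an ionic annulation under mild base. On step economy it is shorter after the key step (two steps against five), but this is likely to be lost again on the way to A5 and A6.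

Alternative 3: Ring A is cut at the C1–C2 bond only, which unfolds it into a polyketide-like chain. Base would convert the open-chain keto enol ether A8 (ethyl (E)-7-[3-(benzyloxy)-5-methylphenoxy]-4-methoxy-2,6-dioxohept-4-enoate) into the enolate at the aryloxy-bearing carbon. This enolate attacks the ketone of the alpha-keto ester (C1–C2 bond), and loss of water with enolisation of the C3 carbonyl would give the benzoate A7.
- In its favour: the approach is biomimetic and short on paper. The ring arrives aromatic without an oxidation step, the methoxy group at C5 is in place before the ring closes, and the ester at C1 needs only reduction to reach the hydroxymethyl level.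
- Against it here: A8 must be assembled by acylations of a polycarbonyl chain in which the most acidic position is not always the one that must react. The enol ether has to hold the two arms cis. The doubly activated C6 methylene competes with the aryloxy carbon as the nucleophile. Tricarbonyl chains of this kind also close readily through oxygen to pyranones, here with loss of the methoxy group, so the wanted carbocyclisation is only one of several channels.
- Comparison: on structure both plans build ring A from an open chain that already carries the aryloxy group on an sp3 carbon, and the alternative is the better in delivering the C5 methyl ether and the aromatic ring without steps 5 to 7. On mechanism the chosen annulation has one productive ring size and a strong thermodynamic sink, whereas the aldol folding must win against oxygen cyclisation and the wrong enolate. On step economy the alternative is about equal from A7 onwards (reduction, debenzylation, esterification), and its total length depends on how many steps A8 costs.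

Key step: step 4

Assumption: enone 6 is drawn as the (Z) isomer (aryloxy and silyloxymethyl groups cis), the isomer expected to prevail; the (E) isomer would give the same annulation product, since this carbon becomes sp3 in step 4.

## Route

Step 1
Reactants: 1 orcinol (5-methylbenzene-1,3-diol)
Product: 2 3-(benzyloxy)-5-methylphenol
Conditions: BnBr (limiting), K2CO3, acetone, reflux; 1 in excess
Reagents that add atoms: benzyl bromide, BrCc1ccccc1
Why: Williamson ether synthesis (SN2 at the benzylic carbon); the two hydroxyls of 1 are equivalent, so an excess of 1 should hold the reaction at the mono-ether, and unreacted 1 is removed by aqueous extraction. No stereocentre is formed.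

Step 2
Reactants: 2 3-(benzyloxy)-5-methylphenol; 3 dimethyl (1-diazo-2-oxopropyl)phosphonate
Product: 4 dimethyl {1-[3-(benzyloxy)-5-methylphenoxy]-2-oxopropyl}phosphonate (racemic)
Conditions: Rh2(OAc)4 (cat.), PhMe, 90 °C, slow addition of nitrile-free 3
Reagents that add atoms: none
Why: Rhodium carbenoid O–H insertion: Rh2(OAc)4 converts 3 into an electrophilic carbenoid that is captured by the phenol oxygen of 2 (oxonium ylide, then proton shift), which joins the ring B oxygen to the future C2 while that carbon is unhindered. The new stereocentre is formed racemic and is destroyed in step 3.

Step 3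
Reactants: 4 dimethyl {1-[3-(benzyloxy)-5-methylphenoxy]-2-oxopropyl}phosphonate; 5 2-[(tert-butyldiphenylsilyl)oxy]acetaldehyde
Product: 6 (3Z)-3-[3-(benzyloxy)-5-methylphenoxy]-5-[(tert-butyldiphenylsilyl)oxy]pent-3-en-2-one
Conditions: NaH, THF, 0 °C; then 5, 0 °C to rt
Reagents that add atoms: none
Why: Horner–Wadsworth–Emmons olefination: the sodium enolate of 4 adds to 5 and loses dimethyl phosphate, so the C=C bond can only form at the aryloxy-bearing carbon. The isomer with the acetyl group trans to the silyloxymethyl group, (Z) by the sequence rules, should predominate, and no stereocentre is formed.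

Step 4
Reactants: 6 (3Z)-3-[3-(benzyloxy)-5-methylphenoxy]-5-[(tert-butyldiphenylsilyl)oxy]pent-3-en-2-one; 7 dimethyl malonate
Product: 9 methyl 5-[3-(benzyloxy)-5-methylphenoxy]-6-{[(tert-butyldiphenylsilyl)oxy]methyl}-2,4-dioxocyclohexane-1-carboxylate (mixture of diastereomers), via Michael adduct 8 (not isolated)
Conditions: NaOMe, MeOH/THF, 0 °C then 50 °C; cold 1 M HCl work-up
Reagents that add atoms: none
Why: Methoxide turns 7 into its stabilised carbanion, which adds to the beta-carbon of 6 (C1–C6 bond) to give 8; the aryloxy oxygen is only a weak donor, so this carbon remains the one soft electrophilic site, whereas the alpha-carbon is an sp2 carbon with a poor leaving group and cannot be substituted. Under the equilibrating alkoxide conditions the methyl ketone enolate of 8 then attacks one ester group in a 6-exo-trig Claisen (Dieckmann-type) closure (C4–C5 bond), and expulsion of methoxide followed by deprotonation of the new beta-dicarbonyl system makes the sequence irreversible. The closest known reaction type is the Michael–Claisen annulation of malonic esters with enones to cyclohexane-1,3-diones. Ring size secures the site of closure: the enolate on the aryloxy side could only form a four-membered ring, and displacement of aryloxide by the malonate carbanion to a cyclopropane should be far slower than acylation because aryloxide is a much poorer leaving group than halide. Three stereocentres arise, at C1, C2 and C6 of the future ring A; C2 and C6 are epimerisable and should settle under thermodynamic control with their substituents equatorial, C1 is set without control, and none matters because all three vanish in steps 5 and 7. The benzyl and silyl ethers are spectators, and cold acidification releases 9 from its sodium enolate.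

Step 5
Reactants: 9 methyl 5-[3-(benzyloxy)-5-methylphenoxy]-6-{[(tert-butyldiphenylsilyl)oxy]methyl}-2,4-dioxocyclohexane-1-carboxylate
Product: 11 4-[3-(benzyloxy)-5-methylphenoxy]-5-{[(tert-butyldiphenylsilyl)oxy]methyl}cyclohexane-1,3-dione (mixture of diastereomers), via keto acid 10 (not isolated)
Conditions: LiCl, H2O, DMSO, 120 °C; dilute HCl work-up
Reagents that add atoms: none
Why: Krapcho dealkoxycarbonylation: chloride demethylates the beta-keto ester by SN2 at the methyl group, and carboxylate 10, which is beta to the C5 carbonyl, loses CO2. The neutral medium spares the silyl and benzyl ethers; the C6 stereocentre disappears and C1 and C2 remain as an inconsequential mixture.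

Step 6
Reactants: 11 4-[3-(benzyloxy)-5-methylphenoxy]-5-{[(tert-butyldiphenylsilyl)oxy]methyl}cyclohexane-1,3-dione
Product: 12 6-[3-(benzyloxy)-5-methylphenoxy]-5-{[(tert-butyldiphenylsilyl)oxy]methyl}-3-methoxycyclohex-2-en-1-one (mixture of diastereomers)
Conditions: MeOH, camphorsulfonic acid (cat.), 3 Å molecular sieves, rt
Reagents that add atoms: methanol, CO
Why: Acid-catalysed enol etherification of a vinylogous acid under equilibrium control: methanol should add at the C5 carbonyl, flanked by a methylene, and not at C3, where the aryloxy-bearing neighbour hinders approach and inductively destabilises the oxocarbenium-like intermediate. The tert-butyldiphenylsilyl ether tolerates catalytic sulfonic acid in methanol at room temperature, and no stereocentre is created.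

Step 7
Reactants: 12 6-[3-(benzyloxy)-5-methylphenoxy]-5-{[(tert-butyldiphenylsilyl)oxy]methyl}-3-methoxycyclohex-2-en-1-one
Product: 15 2-[3-(benzyloxy)-5-methylphenoxy]-3-{[(tert-butyldiphenylsilyl)oxy]methyl}-5-methoxyphenol, via silyl dienol ether 13 (not isolated), via aryl silyl ether 14 (not isolated)
Conditions: LiN(iPr)2, Me3SiCl, THF, −78 °C; evaporate, pentane, filter; DDQ, PhMe, 0 °C to rt; aq. citric acid, MeOH
Reagents that add atoms: none
Why: Kinetic enolisation with in situ silylation should give cyclohexa-1,3-diene 13 (a dienol ether from gamma-deprotonation would converge on the same arene), and DDQ dehydrogenation of a cyclohexadiene to an arene (hydride abstraction at C6, proton loss from C1) then gives 14, whose silyl group shields the new phenol from the oxidant until the mildly acidic work-up releases 15. Both remaining stereocentres are erased.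

Step 8
Reactants: 15 2-[3-(benzyloxy)-5-methylphenoxy]-3-{[(tert-butyldiphenylsilyl)oxy]methyl}-5-methoxyphenol
Product: 17 3-(hydroxymethyl)-2-(3-hydroxy-5-methylphenoxy)-5-methoxyphenol, via silyl ether 16 (not isolated)
Conditions: H2 (1 atm), Pd/C, THF, rt; then Ar purge, Bu4NF, AcOH, rt
Reagents that add atoms: none
Why: Hydrogenolysis of the aryl benzyl ether over palladium on carbon is much faster than cleavage of the silyl-protected benzylic C–O bond of ring A, and fluoride then removes the silyl group by Si–F bond formation, with acetic acid keeping the phenols protonated. Debenzylating before the ester exists avoids hydrogenolysis of a benzylic ester.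

Step 9
Reactants: 17 3-(hydroxymethyl)-2-(3-hydroxy-5-methylphenoxy)-5-methoxyphenol; 18 palmitic acid (hexadecanoic acid)
Product: 19 Betaethrin H, [3-hydroxy-2-(3-hydroxy-5-methylphenoxy)-5-methoxyphenyl]methyl hexadecanoate
Conditions: PPh3, DIAD, THF, 0 °C to rt
Reagents that add atoms: none
Why: Mitsunobu esterification: the carboxylic acid, far more acidic than either phenol, protonates the betaine, and its carboxylate displaces the activated primary benzylic oxygen by SN2, so only the alcohol is esterified and both phenols stay free. No stereocentre is involved.

## Compound list

1 | orcinol (5-methylbenzene-1,3-diol) | Cc1cc(O)cc(O)c1 | starting material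
2 | 3-(benzyloxy)-5-methylphenol | Cc1cc(O)cc(OCc2ccccc2)c1 | intermediate
3 | dimethyl (1-diazo-2-oxopropyl)phosphonate | CC(=O)C(=[N+]=[N-])P(=O)(OC)OC | starting material
4 | dimethyl {1-[3-(benzyloxy)-5-methylphenoxy]-2-oxopropyl}phosphonate (racemic) | CC(=O)C(Oc1cc(C)cc(OCc2ccccc2)c1)P(=O)(OC)OC | intermediate
5 | 2-[(tert-butyldiphenylsilyl)oxy]acetaldehyde | O=CCO[Si](c1ccccc1)(c1ccccc1)C(C)(C)C | starting material
6 | (3Z)-3-[3-(benzyloxy)-5-methylphenoxy]-5-[(tert-butyldiphenylsilyl)oxy]pent-3-en-2-one | CC(=O)/C(Oc1cc(C)cc(OCc2ccccc2)c1)=C/CO[Si](c1ccccc1)(c1ccccc1)C(C)(C)C | intermediate
7 | dimethyl malonate | COC(=O)CC(=O)OC | starting material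
8 | dimethyl 2-{3-[3-(benzyloxy)-5-methylphenoxy]-1-[(tert-butyldiphenylsilyl)oxy]-4-oxopentan-2-yl}propanedioate (mixture of diastereomers) | COC(=O)C(C(=O)OC)C(CO[Si](c1ccccc1)(c1ccccc1)C(C)(C)C)C(Oc1cc(C)cc(OCc2ccccc2)c1)C(C)=O | intermediate (not isolated)
9 | methyl 5-[3-(benzyloxy)-5-methylphenoxy]-6-{[(tert-butyldiphenylsilyl)oxy]methyl}-2,4-dioxocyclohexane-1-carboxylate (mixture of diastereomers, largely enolised) | COC(=O)C1C(=O)CC(=O)C(Oc2cc(C)cc(OCc3ccccc3)c2)C1CO[Si](c1ccccc1)(c1ccccc1)C(C)(C)C | intermediate
10 | 5-[3-(benzyloxy)-5-methylphenoxy]-6-{[(tert-butyldiphenylsilyl)oxy]methyl}-2,4-dioxocyclohexane-1-carboxylic acid (mixture of diastereomers) | OC(=O)C1C(=O)CC(=O)C(Oc2cc(C)cc(OCc3ccccc3)c2)C1CO[Si](c1ccccc1)(c1ccccc1)C(C)(C)C | intermediate (not isolated)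
11 | 4-[3-(benzyloxy)-5-methylphenoxy]-5-{[(tert-butyldiphenylsilyl)oxy]methyl}cyclohexane-1,3-dione (mixture of diastereomers) | O=C1CC(=O)C(Oc2cc(C)cc(OCc3ccccc3)c2)C(CO[Si](c2ccccc2)(c2ccccc2)C(C)(C)C)C1 | intermediate
12 | 6-[3-(benzyloxy)-5-methylphenoxy]-5-{[(tert-butyldiphenylsilyl)oxy]methyl}-3-methoxycyclohex-2-en-1-one (mixture of diastereomers) | COC1=CC(=O)C(Oc2cc(C)cc(OCc3ccccc3)c2)C(CO[Si](c2ccccc2)(c2ccccc2)C(C)(C)C)C1 | intermediate
13 | 1-[3-(benzyloxy)-5-methylphenoxy]-6-{[(tert-butyldiphenylsilyl)oxy]methyl}-4-methoxy-2-[(trimethylsilyl)oxy]cyclohexa-1,3-diene (racemic) | COC1=CC(O[Si](C)(C)C)=C(Oc2cc(C)cc(OCc3ccccc3)c2)C(CO[Si](c2ccccc2)(c2ccccc2)C(C)(C)C)C1 | intermediate (not isolated)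
14 | {2-[3-(benzyloxy)-5-methylphenoxy]-3-{[(tert-butyldiphenylsilyl)oxy]methyl}-5-methoxyphenoxy}trimethylsilane | COc1cc(O[Si](C)(C)C)c(Oc2cc(C)cc(OCc3ccccc3)c2)c(CO[Si](c2ccccc2)(c2ccccc2)C(C)(C)C)c1 | intermediate (not isolated)
15 | 2-[3-(benzyloxy)-5-methylphenoxy]-3-{[(tert-butyldiphenylsilyl)oxy]methyl}-5-methoxyphenol | COc1cc(O)c(Oc2cc(C)cc(OCc3ccccc3)c2)c(CO[Si](c2ccccc2)(c2ccccc2)C(C)(C)C)c1 | intermediate
16 | 3-{[(tert-butyldiphenylsilyl)oxy]methyl}-2-(3-hydroxy-5-methylphenoxy)-5-methoxyphenol | COc1cc(O)c(Oc2cc(C)cc(O)c2)c(CO[Si](c2ccccc2)(c2ccccc2)C(C)(C)C)c1 | intermediate (not isolated)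
17 | 3-(hydroxymethyl)-2-(3-hydroxy-5-methylphenoxy)-5-methoxyphenol | COc1cc(O)c(Oc2cc(C)cc(O)c2)c(CO)c1 | intermediate
18 | palmitic acid (hexadecanoic acid) | CCCCCCCCCCCCCCCC(=O)O | starting material
19 | Betaethrin H, [3-hydroxy-2-(3-hydroxy-5-methylphenoxy)-5-methoxyphenyl]methyl hexadecanoate | CCCCCCCCCCCCCCCC(=O)OCc1cc(OC)cc(O)c1Oc1cc(C)cc(O)c1 | target

## Step count and least certain steps

Total step count: 9. Longest linear sequence: 9 steps (1 to 19); 3, 5, 7 and 18 are bought and enter directly.

Key step (step 4). The most likely failure is stalling after the conjugate addition, followed by reversal of the addition or base-induced isomerisation of the enone through gamma-deprotonation. The beta-carbon is somewhat deactivated by the alpha-oxygen, and the methyl ketone enolate needed for ring closure is only a minor partner in the equilibrium. Slow displacement of aryloxide by the malonate carbanion and erosion of the silyl ether by methoxide are secondary concerns. The fallback separates the two bond formations and activates the enone with a Lewis acid instead of relying on a basic equilibrium. Setting out from 6, a Mukaiyama–Michael addition of 1-methoxy-1-(trimethylsilyloxy)ethene (catalytic Me3SiOTf, CH2Cl2, −78 °C, aqueous work-up) should give methyl 4-[3-(benzyloxy)-5-methylphenoxy]-3-{[(tert-butyldiphenylsilyl)oxy]methyl}-5-oxohexanoate F1. Its methyl ketone enolate (KOtBu, THF, 0 °C) should close onto the ester in a Claisen cyclisation, and acidification rejoins the route at 11, so step 5 is no longer needed.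

Carbenoid insertion (step 2). The carbenoid may be diverted to the electron-rich ring of 2 (aromatic substitution or cyclopropanation) or to residual nitrile solvent (oxazole formation) instead of inserting into the O–H bond. The fallback builds the same C2–O bond by SN2 chemistry. Setting out from 2, O-alkylation with diethyl (tosyloxymethyl)phosphonate (Cs2CO3, DMF) should give diethyl {[3-(benzyloxy)-5-methylphenoxy]methyl}phosphonate F2. Deprotonation with LiN(iPr)2 at −78 °C and C-acylation with N-methoxy-N-methylacetamide should give diethyl {1-[3-(benzyloxy)-5-methylphenoxy]-2-oxopropyl}phosphonate F3. F3 is then olefinated with 5 under the conditions of step 3, which rejoins the route at 6.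

Enol etherification (step 6). The risk is leakage of the etherification to the C3 carbonyl, together with slow acid-induced loss of the silyl ether if the reaction must be forced. The fallback gives up equilibrium control in favour of an irreversible, acid-free O-methylation with a recycling loop. Setting out from 11, Me3SiCHN2 in toluene/methanol at 0 °C should methylate both enol oxygens. 12 is separated by chromatography from its regioisomer 4-[3-(benzyloxy)-5-methylphenoxy]-5-{[(tert-butyldiphenylsilyl)oxy]methyl}-3-methoxycyclohex-2-en-1-one F4. F4 is hydrolysed back to 11 with dilute HCl in THF and resubmitted, so the route is rejoined at 12.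

Aromatisation (step 7). The risks are incomplete or reversed silylation before the oxidation, and over-oxidation of the electron-rich product or of the benzylic ether position by the quinone. The fallback replaces hydride abstraction by a selenoxide syn-elimination. Setting out from 12, the lithium enolate (LiN(iPr)2, THF, −78 °C) is trapped with PhSeCl to give 6-[3-(benzyloxy)-5-methylphenoxy]-5-{[(tert-butyldiphenylsilyl)oxy]methyl}-3-methoxy-6-(phenylselanyl)cyclohex-2-en-1-one F5, with selenium expected trans to the silyloxymethyl group and therefore cis to the C1 hydrogen. Oxidation with H2O2 in CH2Cl2/pyridine at 0 °C should give the cross-conjugated dienone, which tautomerises to the phenol and rejoins the route at 15.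

Final esterification (step 9). Chemoselectivity may be lost through O-alkylation of a phenol by the activated benzylic alcohol, giving benzyl aryl ether oligomers, if carboxylate attack is slow. The fallback acylates everything and then uses the much higher reactivity of aryl esters towards amines. Setting out from 17, palmitoyl chloride (excess) with pyridine and catalytic 4-(dimethylamino)pyridine in CH2Cl2 should give {3-(hexadecanoyloxy)-2-[3-(hexadecanoyloxy)-5-methylphenoxy]-5-methoxyphenyl}methyl hexadecanoate F6. Pyrrolidine in CH2Cl2 at 0 °C should then cleave only the two aryl esters, which rejoins the route at 19.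

## Further compounds

F1 | step 4 | methyl 4-[3-(benzyloxy)-5-methylphenoxy]-3-{[(tert-butyldiphenylsilyl)oxy]methyl}-5-oxohexanoate (mixture of diastereomers) | COC(=O)CC(CO[Si](c1ccccc1)(c1ccccc1)C(C)(C)C)C(Oc1cc(C)cc(OCc2ccccc2)c1)C(C)=O
F2 | step 2 | diethyl {[3-(benzyloxy)-5-methylphenoxy]methyl}phosphonate | CCOP(=O)(COc1cc(C)cc(OCc2ccccc2)c1)OCC
F3 | step 2 | diethyl {1-[3-(benzyloxy)-5-methylphenoxy]-2-oxopropyl}phosphonate (racemic) | CCOP(=O)(OCC)C(Oc1cc(C)cc(OCc2ccccc2)c1)C(C)=O
F4 | step 6 | 4-[3-(benzyloxy)-5-methylphenoxy]-5-{[(tert-butyldiphenylsilyl)oxy]methyl}-3-methoxycyclohex-2-en-1-one (mixture of diastereomers) | COC1=CC(=O)CC(CO[Si](c2ccccc2)(c2ccccc2)C(C)(C)C)C1Oc1cc(C)cc(OCc2ccccc2)c1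
F5 | step 7 | 6-[3-(benzyloxy)-5-methylphenoxy]-5-{[(tert-butyldiphenylsilyl)oxy]methyl}-3-methoxy-6-(phenylselanyl)cyclohex-2-en-1-one (racemic) | COC1=CC(=O)C(Oc2cc(C)cc(OCc3ccccc3)c2)([Se]c2ccccc2)C(CO[Si](c2ccccc2)(c2ccccc2)C(C)(C)C)C1
F6 | step 9 | {3-(hexadecanoyloxy)-2-[3-(hexadecanoyloxy)-5-methylphenoxy]-5-methoxyphenyl}methyl hexadecanoate | CCCCCCCCCCCCCCCC(=O)OCc1cc(OC)cc(OC(=O)CCCCCCCCCCCCCCC)c1Oc1cc(C)cc(OC(=O)CCCCCCCCCCCCCCC)c1
A1 | alternative 1 | tert-butyl({5-methoxy-3-(methoxymethoxy)-2-[3-(methoxymethoxy)-5-methylphenoxy]phenyl}methoxy)dimethylsilane | COCOc1cc(C)cc(Oc2c(CO[Si](C)(C)C(C)(C)C)cc(OC)cc2OCOC)c1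
A2 | alternative 1 | tert-butyl{[2-(ethynyloxy)-5-methoxy-3-(methoxymethoxy)phenyl]methoxy}dimethylsilane | C#COc1c(CO[Si](C)(C)C(C)(C)C)cc(OC)cc1OCOC
A3 | alternative 1 | 4-(methoxymethoxy)-6-methyl-2H-pyran-2-one | COCOC1=CC(=O)OC(C)=C1
A4 | alternative 2 | 2-[3-(tert-butyldimethylsilyloxy)-5-methylphenoxy]-3-[(tert-butyldimethylsilyloxy)methyl]-5-methoxyphenol | COc1cc(O)c(Oc2cc(C)cc(O[Si](C)(C)C(C)(C)C)c2)c(CO[Si](C)(C)C(C)(C)C)c1
A5 | alternative 2 | 4-[3-(tert-butyldimethylsilyloxy)-5-methylphenoxy]-3-[(tert-butyldimethylsilyloxy)methyl]cyclobut-2-en-1-one (racemic) | O=C1C=C(CO[Si](C)(C)C(C)(C)C)C1Oc1cc(C)cc(O[Si](C)(C)C(C)(C)C)c1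
A6 | alternative 2 | methoxyacetylene (methoxyethyne) | COC#C
A7 | alternative 3 | ethyl 2-[3-(benzyloxy)-5-methylphenoxy]-3-hydroxy-5-methoxybenzoate | CCOC(=O)c1cc(OC)cc(O)c1Oc1cc(C)cc(OCc2ccccc2)c1
A8 | alternative 3 | ethyl (E)-7-[3-(benzyloxy)-5-methylphenoxy]-4-methoxy-2,6-dioxohept-4-enoate | CCOC(=O)C(=O)C/C(OC)=C\C(=O)COc1cc(C)cc(OCc2ccccc2)c1
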